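**Retrosynthetic overview**
1. (−)-Pipoxide 10 ⇐ hydroxyl-directed epoxidation of diene dibenzoate 9; the oxirane of the target is the last ring formed.
2. 9 ⇐ dienal 7 by 1,2-reduction and benzoylation of the primary alcohol.
3. 7 ⇐ semipinacol ring contraction of the seven-membered trans-epoxy alcohol 5 (the carbinol carbon is extruded as CHO, giving the six-membered carbocycle), then vinylogous loss of one benzoate.
4. 5 ⇐ meso dienone dibenzoate 3 by desymmetrising mono-epoxidation (temporary oxirane, absolute configuration) and ketone reduction.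
5. 3 ⇐ tropone 1 by cis-dihydroxylation of C4=C5 and benzoylation. Ring order: seven-membered ring (from tropone) → temporary oxirane → six-membered ring by contraction → final oxirane.

Assumption: benzoyl chloride and the other atom-donating reagents are treated as reagents (given on the reagent lines, not numbered); in 2–5 the ring is numbered C1 (carbonyl or carbinol), C2–C3 (epoxide), C4 and C5 (benzoates), C6=C7.

Nothing here has been run; steps 1, 4 and 5 rest on analogy and on precedent recalled from memory rather than on a checked literature case.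

**Step 1**
Reactants: 1 tropone (cyclohepta-2,4,6-trien-1-one)
Product: 2 cis-4,5-dihydroxycyclohepta-2,6-dien-1-one (meso, 4R,5S)
Conditions: OsO4 (1 mol %), N-methylmorpholine N-oxide (1.05 equiv), acetone–H2O 4:1, 0 °C
Reagents that add atoms: N-methylmorpholine N-oxide, C[N+]1([O-])CCOCC1; water, O
Why: Upjohn syn-dihydroxylation: electrophilic OsO4 should take the one C=C of tropone not directly conjugated to the carbonyl (C4=C5, by analogy with osmylation of dienones and dienoates at the distal alkene), the bis-enone product is deactivated towards a second osmylation, and suprafacial addition gives the cis (meso) diol, so no absolute configuration is needed yet.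

**Step 2**
Reactants: 2 cis-4,5-dihydroxycyclohepta-2,6-dien-1-one
Product: 3 cis-4,5-bis(benzoyloxy)cyclohepta-2,6-dien-1-one (meso, 4R,5S)
Conditions: BzCl (2.4 equiv), pyridine, 4-(dimethylamino)pyridine (5 mol %), CH2Cl2, 0 °C
Reagents that add atoms: benzoyl chloride, O=C(Cl)c1ccccc1
Why: Standard 4-(dimethylamino)pyridine-catalysed esterification of both secondary alcohols; one benzoate becomes the C3 benzoate of the target, its twin is the leaving group that later unveils the diene, and the compound stays meso.

**Step 3**
Reactants: 3 cis-4,5-bis(benzoyloxy)cyclohepta-2,6-dien-1-one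
Product: 4 (2R,3R,4S,5S)-4,5-bis(benzoyloxy)-2,3-epoxycyclohept-6-en-1-one (epoxide trans to both benzoates)
Conditions: 9-amino(9-deoxy)epi-quinidine (10 mol %), CF3CO2H (20 mol %), 50% aq. H2O2 (1.5 equiv), 1,4-dioxane, 20 °C
Reagents that add atoms: hydrogen peroxide, OO
Why: Proposed new method: a catalyst-controlled desymmetrising Weitz–Scheffer mono-epoxidation of a meso cyclohepta-2,6-dienone, in which the chiral primary ammonium salt forms a cross-conjugated iminium ion and distinguishes the two enantiotopic β-carbons, hydroperoxide adds to C3 anti to the neighbouring benzoate and the enamine closes the oxirane (setting C2 and C3 and thereby fixing which benzoate-bearing carbon becomes C3 of the target), while the epoxy ketone formed is a poorer iminium substrate so the second enone survives; the closest known reaction is the cinchona primary-amine salt/H2O2 asymmetric epoxidation of simple cyclic enones such as cyclohept-2-enone, and the quinine-derived pseudo-enantiomer of the amine is used instead if the sense of induction turns out reversed.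

**Step 4**
Reactants: 4 (2R,3R,4S,5S)-4,5-bis(benzoyloxy)-2,3-epoxycyclohept-6-en-1-one
Product: 5 (1R,2S,3S,4S,5S)-4,5-bis(benzoyloxy)-2,3-epoxycyclohept-6-en-1-ol (hydroxyl trans to the epoxide, cis to the benzoates)
Conditions: NaBH4, CeCl3·7H2O, MeOH, −78 °C
Reagents that add atoms: none
Why: Luche 1,2-reduction: hydride is expected to reach the carbonyl from the epoxide face, opposite the two benzoates that shield the other face across the ring and in line with the trans selectivity reported for Luche reductions of cyclic 2,3-epoxy ketones, giving the trans-epoxy alcohol (C1 R) whose carbinol hydrogen is syn to the epoxide and so cannot migrate in step 5.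

**Step 5**
Reactants: 5 (1R,2S,3S,4S,5S)-4,5-bis(benzoyloxy)-2,3-epoxycyclohept-6-en-1-ol
Product: 7 (1S,6S)-5-formyl-6-hydroxycyclohexa-2,4-dien-1-yl benzoate, via ring-contracted hydroxy aldehyde 6 (not isolated)
Conditions: BF3·OEt2 (20 mol %), CH2Cl2, −78 °C; then Et3N (3 equiv), −78 → 0 °C
Reagents that add atoms: none
Why: Semipinacol rearrangement of a 2,3-epoxy alcohol with ring contraction: Lewis-acid opening of the oxirane at C2 is concerted with anti-periplanar 1,2-shift of the ring vinyl carbon C7 from C1 to C2, pushed by the carbinol oxygen that becomes the aldehyde, so the seven-membered ring becomes formylcyclohexene 6 with the epoxide oxygen kept on old C3 with retention (trans to the adjacent benzoate); triethylamine then causes vinylogous E1cB loss of the remote benzoate through the dienolate to give the conjugated dienal, erasing the two stereocentres no longer needed.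

**Step 6**
Reactants: 7 (1S,6S)-5-formyl-6-hydroxycyclohexa-2,4-dien-1-yl benzoate (used crude, cold)
Product: 8 (1S,6S)-6-hydroxy-5-(hydroxymethyl)cyclohexa-2,4-dien-1-yl benzoate
Conditions: NaBH4, CeCl3·7H2O, MeOH, −40 °C
Reagents that add atoms: none
Why: Luche 1,2-reduction of the dienal to the primary allylic alcohol; no stereocentre is touched and the benzoate survives at low temperature.

**Step 7**
Reactants: 8 (1S,6S)-6-hydroxy-5-(hydroxymethyl)cyclohexa-2,4-dien-1-yl benzoate
Product: 9 [(5S,6S)-5-(benzoyloxy)-6-hydroxycyclohexa-1,3-dien-1-yl]methyl benzoate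
Conditions: BzCl (1.05 equiv), 2,4,6-collidine, CH2Cl2, −40 → 0 °C
Reagents that add atoms: benzoyl chloride, O=C(Cl)c1ccccc1
Why: Chemoselective esterification: the unhindered primary allylic alcohol is benzoylated much faster than the secondary alcohol flanked by the substituted ring carbon, the same differentiation the natural product shows.

**Step 8**
Reactants: 9 [(5S,6S)-5-(benzoyloxy)-6-hydroxycyclohexa-1,3-dien-1-yl]methyl benzoate
Product: 10 (−)-pipoxide, [(1R,2R,3S,6S)-3-(benzoyloxy)-2-hydroxy-7-oxabicyclo[4.1.0]hept-4-en-1-yl]methyl benzoate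
Conditions: VO(acac)2 (5 mol %), t-BuOOH (1.5 equiv), CH2Cl2, 0 °C → rt
Reagents that add atoms: tert-butyl hydroperoxide, CC(C)(C)OO
Why: Hydroxyl-directed vanadium-catalysed (Sharpless–Michaelson) epoxidation: the vanadate ester of the secondary allylic alcohol delivers oxygen only to the adjacent trisubstituted C=C and to the face syn to that hydroxyl, setting C1 (R) and C6 (S) and leaving the other alkene untouched.

**Compound list**
1 | tropone (cyclohepta-2,4,6-trien-1-one) | O=C1C=CC=CC=C1 | starting material
2 | cis-4,5-dihydroxycyclohepta-2,6-dien-1-one (meso, 4R,5S) | O=C1C=C[C@H](O)[C@H](O)C=C1 | intermediate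
3 | cis-4,5-bis(benzoyloxy)cyclohepta-2,6-dien-1-one (meso, 4R,5S) | O=C1C=C[C@H](OC(=O)c2ccccc2)[C@H](OC(=O)c2ccccc2)C=C1 | intermediate
4 | (2R,3R,4S,5S)-4,5-bis(benzoyloxy)-2,3-epoxycyclohept-6-en-1-one | O=C1C=C[C@H](OC(=O)c3ccccc3)[C@H](OC(=O)c3ccccc3)[C@H]2O[C@@H]12 | intermediate
5 | (1R,2S,3S,4S,5S)-4,5-bis(benzoyloxy)-2,3-epoxycyclohept-6-en-1-ol | O[C@@H]1C=C[C@H](OC(=O)c3ccccc3)[C@H](OC(=O)c3ccccc3)[C@H]2O[C@@H]12 | intermediate
6 | (1R,2S,5S,6S)-5-formyl-6-hydroxycyclohex-3-ene-1,2-diyl dibenzoate | O=C[C@H]1C=C[C@H](OC(=O)c2ccccc2)[C@H](OC(=O)c2ccccc2)[C@H]1O | intermediate (not isolated)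
7 | (1S,6S)-5-formyl-6-hydroxycyclohexa-2,4-dien-1-yl benzoate | O=CC1=CC=C[C@H](OC(=O)c2ccccc2)[C@H]1O | intermediate
8 | (1S,6S)-6-hydroxy-5-(hydroxymethyl)cyclohexa-2,4-dien-1-yl benzoate | OCC1=CC=C[C@H](OC(=O)c2ccccc2)[C@H]1O | intermediate
9 | [(5S,6S)-5-(benzoyloxy)-6-hydroxycyclohexa-1,3-dien-1-yl]methyl benzoate | O=C(OCC1=CC=C[C@H](OC(=O)c2ccccc2)[C@H]1O)c1ccccc1 | intermediate
10 | (−)-pipoxide | O=C(OC[C@]12O[C@H]1C=C[C@H](OC(=O)c1ccccc1)[C@H]2O)c1ccccc1 | target

**Totals:** 8 steps; longest linear sequence 8 steps (fully linear from tropone).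

**Steps most likely to fail and their fallbacks**

Step 3 (the new desymmetrising epoxidation). Likely failure modes are low enantioselectivity, or dienamine formation followed by loss of benzoic acid to a 4-benzoyloxytropone. The fallback uses only known chemistry, sets out from 3 and returns at 5. Dibenzoate 3 is epoxidised without chiral control (t-BuOOH, catalytic DBU, CH2Cl2, −20 °C; ordinary Weitz–Scheffer epoxidation, still anti to the benzoates), which gives 4 together with its mirror image, the ent-epoxy ketone F1. Luche reduction as in step 4 gives 5 together with the ent-epoxy alcohol F2. Kinetic resolution with Burkholderia cepacia lipase and vinyl acetate (MTBE, 30 °C) should acetylate the (1R)-alcohol 5 (Kazlauskas rule) to the acetate F3. F3 is separated from unreacted F2 and deacetylated by the same lipase in n-butanol/MTBE, which leaves the benzoates alone, to return 5.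

Step 4 (face selectivity of the reduction). If hydride enters from the other face, the product is the cis-epoxy alcohol, which would mainly undergo hydride shift in step 5. The fallback sets out from 4 and returns at 5. The reduction product, the C1-epimeric cis-epoxy alcohol F4, is inverted by a Mitsunobu reaction with chloroacetic acid (PPh3, diisopropyl azodicarboxylate, toluene, 0 °C) to the chloroacetate F5. The chloroacetyl group is then removed selectively with thiourea/NaHCO3 (EtOH–THF, 50 °C), which does not touch the benzoates, to give 5.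

Step 5 (the ring contraction). Likely failure modes are participation of the neighbouring benzoate in epoxide opening, and aromatisation of the dienal. The fallback sets out from 5 and returns at 8. The rearrangement is run in the epoxy silyl ether mode: 5 is silylated (Et3SiCl, imidazole, CH2Cl2) to the triethylsilyl ether F6. With catalytic methylaluminium bis(4-bromo-2,6-di-tert-butylphenoxide) (CH2Cl2, −78 °C), F6 rearranges with silyl transfer to the β-silyloxy aldehyde F7, in which the new hydroxyl is protected against acyl migration and retro-aldol cleavage. DBU (−40 °C) eliminates benzoic acid to the silyl-protected dienal F8. Luche reduction gives the silyl ether F9, and AcOH–THF–H2O removes the silyl group to rejoin the route at 8.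

**Further compounds**
F1 | step 3 | (2S,3S,4R,5R)-4,5-bis(benzoyloxy)-2,3-epoxycyclohept-6-en-1-one (mirror image of 4) | O=C1C=C[C@@H](OC(=O)c3ccccc3)[C@@H](OC(=O)c3ccccc3)[C@@H]2O[C@H]12
F2 | step 3 | (1S,2R,3R,4R,5R)-4,5-bis(benzoyloxy)-2,3-epoxycyclohept-6-en-1-ol (mirror image of 5) | O[C@H]1C=C[C@@H](OC(=O)c3ccccc3)[C@@H](OC(=O)c3ccccc3)[C@@H]2O[C@H]12
F3 | step 3 | acetate of 5 at the C1 hydroxyl | CC(=O)O[C@@H]1C=C[C@H](OC(=O)c3ccccc3)[C@H](OC(=O)c3ccccc3)[C@H]2O[C@@H]12
F4 | step 4 | (1S,2S,3S,4S,5S)-4,5-bis(benzoyloxy)-2,3-epoxycyclohept-6-en-1-ol (C1 epimer of 5, cis-epoxy alcohol) | O[C@H]1C=C[C@H](OC(=O)c3ccccc3)[C@H](OC(=O)c3ccccc3)[C@H]2O[C@@H]12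
F5 | step 4 | chloroacetate of 5 at the C1 hydroxyl | O=C(CCl)O[C@@H]1C=C[C@H](OC(=O)c3ccccc3)[C@H](OC(=O)c3ccccc3)[C@H]2O[C@@H]12
F6 | step 5 | triethylsilyl ether of 5 | CC[Si](CC)(CC)O[C@@H]1C=C[C@H](OC(=O)c3ccccc3)[C@H](OC(=O)c3ccccc3)[C@H]2O[C@@H]12
F7 | step 5 | triethylsilyl ether of 6 at the secondary hydroxyl | O=C[C@H]1C=C[C@H](OC(=O)c2ccccc2)[C@H](OC(=O)c2ccccc2)[C@H]1O[Si](CC)(CC)CC
F8 | step 5 | triethylsilyl ether of 7 | O=CC1=CC=C[C@H](OC(=O)c2ccccc2)[C@H]1O[Si](CC)(CC)CC
F9 | step 5 | triethylsilyl ether of 8 at the secondary hydroxyl | OCC1=CC=C[C@H](OC(=O)c2ccccc2)[C@H]1O[Si](CC)(CC)CC
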